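The route rests on disconnecting the C2–C3 bond of ring C. In flavanone numbering, C2 is benzylic to ring B and bound to O1, while C3 is a methylene beside the C4 ketone; a rhodium carbene at C3 can therefore insert into a benzylic ether C–H bond of an O-benzylated phloroacetophenone. One operation forms the C2–C3 bond, closes ring C and sets the (S) centre at C2 under catalyst control. The precursor is a terminal diazo ketone on ring A, flanked by the fully assembled ring B benzyl ether and a triisopropylsilyl ether, with all hydroxyl groups silylated so that one buffered fluoride treatment ends the synthesis.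

Key step: step 11

Abbreviations: TIPS = triisopropylsilyl; TES = triethylsilyl; ArB = 4-methoxy-3-(3-methylbut-2-en-1-yl)-5-[(E)-3-methyl-3-(triethylsilyloxy)but-1-en-1-yl]phenyl.

Assumption: one enantiomer of Rh2(PTTL)4 is taken to select the pro-S benzylic hydrogen of 16; a trial run shows which, and that one is used.

Remark: 12 is sold as its monohydrate and is dried (toluene azeotrope) before step 8.

Step 1
Reactants: 1 3-bromo-4-hydroxybenzaldehyde; 2 3-chloro-3-methylbut-1-yne
Product: 3 3-bromo-4-[(2-methylbut-3-yn-2-yl)oxy]benzaldehyde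
Conditions: K2CO3, KI (cat.), CuI (cat.), acetone, 55 °C
Reagents that add atoms: none
Why: Copper-assisted Williamson-type O-propargylation of the acidic phenoxide with the tertiary propargylic chloride should give the 1,1-dimethylpropargyl aryl ether without touching the aldehyde or the aryl bromide.

Step 2
Reactants: 3 3-bromo-4-[(2-methylbut-3-yn-2-yl)oxy]benzaldehyde
Product: 4 3-bromo-4-[(2-methylbut-3-en-2-yl)oxy]benzaldehyde
Conditions: H2 (1 atm), Pd/CaCO3 poisoned with Pb(OAc)2, quinoline, EtOAc, rt
Reagents that add atoms: none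
Why: Lindlar semihydrogenation should stop at the terminal alkene, since the poisoned palladium surface reduces neither the alkene, the aldehyde nor the aryl bromide at a useful rate.

Step 3
Reactants: 4 3-bromo-4-[(2-methylbut-3-en-2-yl)oxy]benzaldehyde
Product: 6 3-bromo-4-hydroxy-5-(3-methylbut-2-en-1-yl)benzaldehyde, via cyclohexadienone 5 (not isolated)
Conditions: N,N-diethylaniline, 150 °C
Reagents that add atoms: none
Why: The aromatic Claisen rearrangement ([3,3]-sigmatropic shift) should deliver the 1,1-dimethylallyl group with allylic transposition as a prenyl group to the only free ortho carbon, after which 5 tautomerises to the phenol; the amine solvent keeps acid away so that the ortho-prenyl phenol does not close to a chroman.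

Step 4
Reactants: 6 3-bromo-4-hydroxy-5-(3-methylbut-2-en-1-yl)benzaldehyde
Product: 7 3-bromo-4-methoxy-5-(3-methylbut-2-en-1-yl)benzaldehyde
Conditions: MeI, K2CO3, DMF, rt
Reagents that add atoms: iodomethane, CI
Why: Williamson O-methylation of the acidic, doubly ortho-substituted phenoxide with a small electrophile should cap the hydroxyl before the palladium step.

Step 5
Reactants: 7 3-bromo-4-methoxy-5-(3-methylbut-2-en-1-yl)benzaldehyde; 8 2-methylbut-3-en-2-ol
Product: 9 3-[(E)-3-hydroxy-3-methylbut-1-en-1-yl]-4-methoxy-5-(3-methylbut-2-en-1-yl)benzaldehyde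
Conditions: Pd(OAc)2 (5 mol %), P(o-tol)3, Et3N, DMF, 100 °C
Reagents that add atoms: none
Why: Mizoroki–Heck arylation should place the aryl group on the terminal alkene carbon, and because the carbinol carbon carries no hydrogen, β-hydride elimination can only give the conjugated (E)-alkene; the trisubstituted prenyl alkene does not insert.

Step 6
Reactants: 9 3-[(E)-3-hydroxy-3-methylbut-1-en-1-yl]-4-methoxy-5-(3-methylbut-2-en-1-yl)benzaldehyde
Product: 10 4-methoxy-3-(3-methylbut-2-en-1-yl)-5-[(E)-3-methyl-3-(triethylsilyloxy)but-1-en-1-yl]benzaldehyde (ArB–CHO)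
Conditions: TESOTf, 2,6-lutidine, CH2Cl2, −78 to 0 °C
Reagents that add atoms: triethylsilyl trifluoromethanesulfonate, CC[Si](CC)(CC)OS(=O)(=O)C(F)(F)F
Why: Silylation with a silyl triflate and a hindered pyridine base should mask the hindered tertiary alcohol, the only O–H that would later quench base, acylating agent or carbene; the aldehyde has no α hydrogen and is unaffected.

Step 7
Reactants: 10 ArB–CHO
Product: 11 ArB–CH2OH, {4-methoxy-3-(3-methylbut-2-en-1-yl)-5-[(E)-3-methyl-3-(triethylsilyloxy)but-1-en-1-yl]phenyl}methanol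
Conditions: NaBH4, MeOH/THF, 0 °C
Reagents that add atoms: none
Why: Borohydride reduction of the aryl aldehyde should give the primary benzylic alcohol and leave the silyl ether and both alkenes alone.

Step 8
Reactants: 12 2',4',6'-trihydroxyacetophenone
Product: 13 1-[2-hydroxy-4,6-bis(triisopropylsilyloxy)phenyl]ethan-1-one
Conditions: TIPSCl (2.2 equiv), imidazole, DMF, 0 °C to rt
Reagents that add atoms: chlorotriisopropylsilane, CC(C)[Si](Cl)(C(C)C)C(C)C
Why: Silylation with a bulky chlorosilane should take the para hydroxyl and one ortho hydroxyl, while the last ortho hydroxyl, held in a hydrogen bond to the acetyl oxygen, reacts far more slowly, so the reaction can be stopped at the bis-silyl ether.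

Step 9
Reactants: 13 1-[2-hydroxy-4,6-bis(triisopropylsilyloxy)phenyl]ethan-1-one; 11 ArB–CH2OH
Product: 14 1-[2-(ArB-methoxy)-4,6-bis(triisopropylsilyloxy)phenyl]ethan-1-one
Conditions: PPh3, DIAD, THF, 0 °C to rt
Reagents that add atoms: none
Why: Mitsunobu etherification activates the primary benzylic alcohol as its alkoxyphosphonium salt, which the phenoxide of the single free hydroxyl should displace under neutral conditions that spare the aryl silyl ethers and the tertiary silyl ether.

Step 10
Reactants: 14 1-[2-(ArB-methoxy)-4,6-bis(triisopropylsilyloxy)phenyl]ethan-1-one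
Product: 16 2-diazo-1-[2-(ArB-methoxy)-4,6-bis(triisopropylsilyloxy)phenyl]ethan-1-one, via trifluoroacetyl ketone 15 (not isolated)
Conditions: LiN(SiMe3)2, THF, −78 °C, then CF3CO2CH2CF3; crude 15, 4-acetamidobenzenesulfonyl azide, Et3N, H2O, MeCN, rt
Reagents that add atoms: 4-acetamidobenzenesulfonyl azide, CC(=O)Nc1ccc(cc1)S(=O)(=O)N=[N+]=[N-] (the two diazo nitrogens of 16); 2,2,2-trifluoroethyl trifluoroacetate, FC(F)(F)COC(=O)C(F)(F)F (the trifluoroacetyl group of 15, lost again)
Why: In this deacylative Regitz diazo transfer the kinetic lithium enolate of the methyl ketone is C-trifluoroacetylated, and 1,3-diketone 15 should take up the diazo group from the sulfonyl azide and lose the trifluoroacetyl group as the N-sulfonyl amide, so neither diazomethane nor an acid chloride is needed.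

Step 11
Reactants: 16 2-diazo-1-[2-(ArB-methoxy)-4,6-bis(triisopropylsilyloxy)phenyl]ethan-1-one
Product: 17 (2S)-2-ArB-5,7-bis(triisopropylsilyloxy)chroman-4-one
Conditions: Rh2(PTTL)4 (2 mol %) of the handedness that delivers the (2S) product, CH2Cl2, 0 °C, slow addition of 16, 4 Å molecular sieves
Reagents that add atoms: none
Why: Proposed new method: Rh2(PTTL)4, dirhodium tetrakis[N-phthaloyl-tert-leucinate], should expel N2 from 16 to give an electrophilic rhodium carbene at the future C3, which takes one benzylic hydrogen of the aryl–O–CH2–aryl ether through a concerted, asynchronous C–H–C transition state and forms the C2–C3 bond with retention at carbon. The closest known reaction types are the insertion of carbenes from 2-alkoxyaryl diazo ketones into the ether α C–H bond under dirhodium tetracarboxylates to give chroman-4-ones, and the enantioselective insertion into aryl benzyl ether C–H bonds by phthaloyl amino acid dirhodium catalysts in the five-membered series; a terminal acceptor carbene closing a 2-aryl chromanone with high enantioselectivity is untested. Ring C closes by 1,6 C–H insertion through a six-atom array (carbene carbon, carbonyl carbon, two ring A carbons, O1, C2), the only activated C–H bond within reach because the 1,5 position is an oxygen atom. The C2 stereocentre is set by catalyst control: the pocket formed by the four phthalimido walls must present the pro-S hydrogen to the carbene, and retentive insertion then gives (S). The step needs insertion to win over attack of O1 on the carbene (oxonium ylide, then Stevens benzyl shift to a 2-benzylbenzofuran-3-one) and over reaction at the other ortho oxygen. The C–H bond activated by both the ether oxygen and electron-rich ring B, the bulky electron-poor carboxylates, and the TIPS ether at the other ortho oxygen (no α C–H bond, screened from the metal) should secure this; both alkenes are too remote for intramolecular cyclopropanation and slow addition limits intermolecular reaction.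

Step 12
Reactants: 17 (2S)-2-ArB-5,7-bis(triisopropylsilyloxy)chroman-4-one
Product: 18 (2S)-5,7-dihydroxy-2-{3-[(E)-3-hydroxy-3-methylbut-1-en-1-yl]-4-methoxy-5-(3-methylbut-2-en-1-yl)phenyl}chroman-4-one
Conditions: Bu4NF, AcOH (1:1.2), THF, 0 °C to rt
Reagents that add atoms: none
Why: Fluoride-mediated desilylation should cleave the two aryl silyl ethers and the tertiary silyl ether, while the acetic acid buffer keeps phenoxide and enolate concentrations low so that ring C does not open to the chalcone and C2 keeps its configuration, and the absence of strong acid protects the tertiary allylic alcohol.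

Compound list
1 | 3-bromo-4-hydroxybenzaldehyde | O=Cc1ccc(O)c(Br)c1 | starting material
2 | 3-chloro-3-methylbut-1-yne | CC(C)(Cl)C#C | starting material
3 | 3-bromo-4-[(2-methylbut-3-yn-2-yl)oxy]benzaldehyde | O=Cc1ccc(OC(C)(C)C#C)c(Br)c1 | intermediate
4 | 3-bromo-4-[(2-methylbut-3-en-2-yl)oxy]benzaldehyde | O=Cc1ccc(OC(C)(C)C=C)c(Br)c1 | intermediate
5 | 5-bromo-3-(3-methylbut-2-en-1-yl)-4-oxocyclohexa-1,5-diene-1-carbaldehyde (racemic, not isolated) | O=CC1=CC(CC=C(C)C)C(=O)C(Br)=C1 | intermediate
6 | 3-bromo-4-hydroxy-5-(3-methylbut-2-en-1-yl)benzaldehyde | O=Cc1cc(Br)c(O)c(CC=C(C)C)c1 | intermediate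
7 | 3-bromo-4-methoxy-5-(3-methylbut-2-en-1-yl)benzaldehyde | O=Cc1cc(Br)c(OC)c(CC=C(C)C)c1 | intermediate
8 | 2-methylbut-3-en-2-ol | C=CC(C)(C)O | starting material
9 | 3-[(E)-3-hydroxy-3-methylbut-1-en-1-yl]-4-methoxy-5-(3-methylbut-2-en-1-yl)benzaldehyde | O=Cc1cc(/C=C/C(C)(C)O)c(OC)c(CC=C(C)C)c1 | intermediate
10 | 4-methoxy-3-(3-methylbut-2-en-1-yl)-5-[(E)-3-methyl-3-(triethylsilyloxy)but-1-en-1-yl]benzaldehyde | O=Cc1cc(/C=C/C(C)(C)O[Si](CC)(CC)CC)c(OC)c(CC=C(C)C)c1 | intermediate
11 | {4-methoxy-3-(3-methylbut-2-en-1-yl)-5-[(E)-3-methyl-3-(triethylsilyloxy)but-1-en-1-yl]phenyl}methanol | OCc1cc(/C=C/C(C)(C)O[Si](CC)(CC)CC)c(OC)c(CC=C(C)C)c1 | intermediate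
12 | 2',4',6'-trihydroxyacetophenone | CC(=O)c1c(O)cc(O)cc1O | starting material
13 | 1-[2-hydroxy-4,6-bis(triisopropylsilyloxy)phenyl]ethan-1-one | CC(=O)c1c(O)cc(O[Si](C(C)C)(C(C)C)C(C)C)cc1O[Si](C(C)C)(C(C)C)C(C)C | intermediate
14 | 1-{2-[(4-methoxy-3-(3-methylbut-2-en-1-yl)-5-((E)-3-methyl-3-(triethylsilyloxy)but-1-en-1-yl)phenyl)methoxy]-4,6-bis(triisopropylsilyloxy)phenyl}ethan-1-one | CC(=O)c1c(OCc2cc(CC=C(C)C)c(OC)c(/C=C/C(C)(C)O[Si](CC)(CC)CC)c2)cc(O[Si](C(C)C)(C(C)C)C(C)C)cc1O[Si](C(C)C)(C(C)C)C(C)C | intermediate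
15 | 4,4,4-trifluoro-1-{2-[(4-methoxy-3-(3-methylbut-2-en-1-yl)-5-((E)-3-methyl-3-(triethylsilyloxy)but-1-en-1-yl)phenyl)methoxy]-4,6-bis(triisopropylsilyloxy)phenyl}butane-1,3-dione (not isolated) | O=C(CC(=O)c1c(OCc2cc(CC=C(C)C)c(OC)c(/C=C/C(C)(C)O[Si](CC)(CC)CC)c2)cc(O[Si](C(C)C)(C(C)C)C(C)C)cc1O[Si](C(C)C)(C(C)C)C(C)C)C(F)(F)F | intermediate
16 | 2-diazo-1-{2-[(4-methoxy-3-(3-methylbut-2-en-1-yl)-5-((E)-3-methyl-3-(triethylsilyloxy)but-1-en-1-yl)phenyl)methoxy]-4,6-bis(triisopropylsilyloxy)phenyl}ethan-1-one | [N-]=[N+]=CC(=O)c1c(OCc2cc(CC=C(C)C)c(OC)c(/C=C/C(C)(C)O[Si](CC)(CC)CC)c2)cc(O[Si](C(C)C)(C(C)C)C(C)C)cc1O[Si](C(C)C)(C(C)C)C(C)C | intermediate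
17 | (2S)-2-{4-methoxy-3-(3-methylbut-2-en-1-yl)-5-[(E)-3-methyl-3-(triethylsilyloxy)but-1-en-1-yl]phenyl}-5,7-bis(triisopropylsilyloxy)chroman-4-one | O=C1C[C@@H](c2cc(CC=C(C)C)c(OC)c(/C=C/C(C)(C)O[Si](CC)(CC)CC)c2)Oc2cc(O[Si](C(C)C)(C(C)C)C(C)C)cc(O[Si](C(C)C)(C(C)C)C(C)C)c12 | intermediate
18 | (2S)-5,7-dihydroxy-2-{3-[(E)-3-hydroxy-3-methylbut-1-en-1-yl]-4-methoxy-5-(3-methylbut-2-en-1-yl)phenyl}chroman-4-one | COc1c(/C=C/C(C)(C)O)cc([C@@H]2CC(=O)c3c(O)cc(O)cc3O2)cc1CC=C(C)C | target

Total step count: 12.
Longest linear sequence: 11 steps (steps 1 to 7 and 9 to 12, from 1); step 8 is the one-step branch from 12.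

Steps most likely to fail

1. Step 11. The ether oxygen O1 may attack the carbene faster than the C–H bond is reached, leading through ylide formation and benzyl migration away from ring C. Alternatively, the small terminal carbene may be discriminated too weakly between the two enantiotopic hydrogens, so that the centre at C2 forms with low selectivity.

   Fallback (known chemistry; sets out from 13 and 10, returns at 17): the dilithium phenoxide–enolate of 13 (LiN(SiMe3)2, 2.2 equiv, THF, −78 °C) would be added to aldehyde 10 to give the racemic aldol adduct F1. An intramolecular Mitsunobu etherification (PPh3, DIAD, THF) would then close the O1–C2 bond to the racemic flavanone F2. Kinetic resolution by asymmetric transfer hydrogenation (RuCl(p-cymene)[(R,R)-TsDPEN], HCO2H/Et3N 1:1, EtOAc, rt) should, by the usual model of this catalyst family, reduce the (R)-ketone to the cis-(2R,4R)-flavan-4-ol F3 and leave 17, which is separated by chromatography. Ring C is thus closed at the C–O bond and the stereocentre comes from resolution, at the cost of half the material.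

2. Step 9. The hydrogen-bonded phenol may be too sluggish a pronucleophile, so that the activated alcohol is consumed by the hydrazide. The electron-rich benzylic phosphonium salt may also ionise and alkylate ring A at carbon.

   Fallback (sets out from 11, returns at 14): alcohol 11 would be converted through its mesylate into the benzylic chloride F4 (MsCl, Et3N, LiCl, THF, 0 °C). Phenol 13 would then be O-alkylated with it under Williamson conditions (K2CO3, Bu4NI (cat.), anhydrous acetone, 50 °C) to give 14.

3. Step 10. C-trifluoroacetylation of the hindered, electron-rich enolate may stay incomplete, or an aryl silyl ether may be hydrolysed by the aqueous amine during the diazo transfer.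

   Fallback (sets out from 14, returns at 16): the kinetic enolate of 14 (LiN(SiMe3)2, THF, −78 °C) would be trapped with Me3SiCl as the trimethylsilyl enol ether F5. Bromination with N-bromosuccinimide (1.0 equiv, THF, −78 °C) should give the α-bromo ketone F6. Treatment with N,N'-ditosylhydrazine and DBU (THF, 0 °C) should then give 16 by N-alkylation and loss of two sulfinate groups.

Further compounds
F1 | step 11 | racemic 3-ArB-3-hydroxy-1-[2-hydroxy-4,6-bis(triisopropylsilyloxy)phenyl]propan-1-one | O=C(CC(O)c1cc(CC=C(C)C)c(OC)c(/C=C/C(C)(C)O[Si](CC)(CC)CC)c1)c1c(O)cc(O[Si](C(C)C)(C(C)C)C(C)C)cc1O[Si](C(C)C)(C(C)C)C(C)C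
F2 | step 11 | racemic 2-ArB-5,7-bis(triisopropylsilyloxy)chroman-4-one | O=C1CC(c2cc(CC=C(C)C)c(OC)c(/C=C/C(C)(C)O[Si](CC)(CC)CC)c2)Oc2cc(O[Si](C(C)C)(C(C)C)C(C)C)cc(O[Si](C(C)C)(C(C)C)C(C)C)c12
F3 | step 11 | (2R,4R)-2-ArB-5,7-bis(triisopropylsilyloxy)chroman-4-ol | O[C@@H]1C[C@H](c2cc(CC=C(C)C)c(OC)c(/C=C/C(C)(C)O[Si](CC)(CC)CC)c2)Oc2cc(O[Si](C(C)C)(C(C)C)C(C)C)cc(O[Si](C(C)C)(C(C)C)C(C)C)c12
F4 | step 9 | ArB–CH2Cl, 5-(chloromethyl)-2-methoxy-1-(3-methylbut-2-en-1-yl)-3-[(E)-3-methyl-3-(triethylsilyloxy)but-1-en-1-yl]benzene | ClCc1cc(/C=C/C(C)(C)O[Si](CC)(CC)CC)c(OC)c(CC=C(C)C)c1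
F5 | step 10 | trimethylsilyl enol ether of 14, 1-[2-(ArB-methoxy)-4,6-bis(triisopropylsilyloxy)phenyl]-1-(trimethylsilyloxy)ethene | C=C(O[Si](C)(C)C)c1c(OCc2cc(CC=C(C)C)c(OC)c(/C=C/C(C)(C)O[Si](CC)(CC)CC)c2)cc(O[Si](C(C)C)(C(C)C)C(C)C)cc1O[Si](C(C)C)(C(C)C)C(C)C
F6 | step 10 | 2-bromo-1-[2-(ArB-methoxy)-4,6-bis(triisopropylsilyloxy)phenyl]ethan-1-one | BrCC(=O)c1c(OCc2cc(CC=C(C)C)c(OC)c(/C=C/C(C)(C)O[Si](CC)(CC)CC)c2)cc(O[Si](C(C)C)(C(C)C)C(C)C)cc1O[Si](C(C)C)(C(C)C)C(C)C
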